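## Analysis of the target

Target 25 is a B-type proanthocyanidin dimer. An epigallocatechin unit (benzo ring A, pyran ring C, pyrogallol ring B) is bonded through C4 to C8' of a (+)-catechin unit (benzo ring D, pyran ring F, catechol ring E), and O3 carries a galloyl ester. Ring C holds three contiguous stereocentres, C2 (R), C3 (R) and C4 (R), with 2,3-cis and 3,4-trans relationships: ring B is equatorial, and the gallate and the C4 aryl group are trans-diaxial. Ring F holds C2' (R) and C3' (S), trans, exactly as in natural (+)-catechin 1. The molecule has twelve phenols (two pyrogallol-type rings that oxidise in air), one ester that can migrate or cleave in base, an acid-labile doubly benzylic C4–C8' bond, and a C2 centre that epimerises in base through a ring-opened quinone methide. The hard part is the congested C4 methine, flanked by two arenes that each carry two ortho oxygens, next to an axial acyloxy group, together with the less common 2,3-cis arrangement. The strategy rests on the 4-hydroxyl of ring B, which is para to C2. In a benzyl-protected open-chain form, the 4-hydroxy-3,5-dibenzyloxybenzyl CH2 that will become C2 can be oxidised to a para-quinone methide, and the ring A oxygen on C8a can add to it to form O1–C2 and close ring C. The reversibility that makes C2 labile in the natural product is thus used to set it.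

## Retrosynthetic reasoning

**25 from 24.** All twelve benzyl ethers are removed in one final hydrogenolysis. Benzyl is the only group that can be taken off thirteen oxygens without acid or base, and the already free ring B hydroxyl of 24 needs no step.

**24 from 22 through 23 (O1–C2).** Ring C is opened at the aryl ether oxygen. C2 is the one centre of the upper unit that can be equilibrated, so it is the safest one to leave for last. Its precursor is a plain CH2 group, which removes one stereocentre from the acyclic chain. The forward reaction must oxidise the ring B phenol of 22 selectively to quinone methide 23 and let the ring A hydroxyl add to the exocyclic carbon, with C2 settling in the 2,3-cis configuration.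

**22 from 21.** The ring B hydroxyl is kept as a silyl ether until directly before the oxidation. The oxidisable phenol is therefore absent during the organometallic, acylation and Lewis acid steps.

**21 from 18 and 19 (C4–C4a).** The bond from C1 of the propane chain to ring A is cut. In the forward sense, the benzylic ester at C1 of 18 ionises next to the electron-rich ring D, and the neighbouring C2 gallate holds the cation as dioxolanylium ion 20. Phenol 19 then attacks anti to the bridging oxygen, through the carbon ortho to its hydroxyl. This disconnection puts the gallate in place before any free phenol exists, makes the same ester the stereodirecting group, and lets both C1 epimers converge. Cutting C4–C8' instead would need a differentiated ring A organometallic and would turn the participation against the desired 3,4-trans relationship.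

**18 from 16 and 17.** Both hydroxyls of diol 16 are esterified with acid 17. The C2 ester is the gallate of the target, and the C1 ester is the leaving group.

**16 from 15, and 15 from 4 (through 14) and 13 (C1–C8').** The bond between the chain and C8' of the catechin unit is made by acyl substitution of ester 13 with aryllithium 14, followed by carbonyl reduction. The configuration at C1 is irrelevant at this stage, so no selectivity is asked of the reduction.

**13 from 10 (through 12) and 11.** The CH2–ring B bond comes from opening glycidate 11 at its terminal carbon with Grignard reagent 12. The stereocentre of 11 is not touched and becomes C3 of the target.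

**10 from 9, 9 from 8, 8 from 5.** Ring B is built from symmetrical diether 5. The carbon between the two benzyloxy groups is hydroxylated through 6 and 7, the new phenol directs bromination to its para position, and the phenol is then silylated.

**4 from 3, 3 from 2, 2 from 1.** The lower unit is taken whole from (+)-catechin 1. All hydroxyls are benzylated and C8 is marked by bromination, so the regiochemistry of the interflavan bond is fixed before coupling.

## Alternatives that were turned down

**Alternative 1:** Both pyran aryl ether bonds, O1–C8a and O1'–C8a', are disconnected. In the forward step the open-chain diol A2, which carries an iodide on ring A and a bromide on ring D, would be closed twice by a zerovalent palladium catalyst with a bulky biaryl phosphine and a carbonate base to give A1.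
- For it: no stereocentre is made during ring closure, so C2 is fixed beforehand. On that point it is stronger than the chosen route.
- Against it: the lower unit cannot be taken from 1, so A2 is an acyclic array of five stereocentres that must be built from scratch.
- Against it: secondary benzylic alkoxides on palladium lose β-hydride readily, and both halides sit between two substituents on electron-rich rings. Two such closures in one operation compound the losses.
- Against it: A1 carries an acetal at O3, so the gallate costs two more steps, one of them acidic next to the acid-labile C4–C8' bond.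
- The chosen route offers the lower unit from the chiral pool, the gallate in place early, and a single ring closure.

**Alternative 2:** Aromatic ring D itself is disconnected (C8a'–C8' and C6'–C7' formed, C4a'–C8a' re-formed). Heating cyclobutenone A4 with siloxyalkyne A5 would pass through a vinylketene, a [2+2] adduct and a 6π closure to give phenol A3.
- For it: the position of the interflavan bond is set by construction, and the ring D oxygens emerge differentiated.
- Against it: A5 demands an alkynyl group on C4 of a finished epigallocatechin unit and its conversion to a silyl ynol ether, and A4 must carry the chiral side chain.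
- Against it: after A3, ring F still has to be closed at O1'–C2' with control of C2', and two silyl groups must be exchanged before the gallate can be introduced.
- The regiochemical problem it solves does not arise in the chosen route, where bromination of 3 fixes C8. The chosen route is much shorter.

**Alternative 3:** Ring F is disconnected at three bonds, C4'–C4a', C3'–C4' and O1'–C2'. Phenol A7, formaldehyde A9 and enol carbonate A8 would combine by ortho-hydroxymethylation on an arylboronic acid template, thermal formation of an ortho-quinone methide and a hetero-Diels–Alder reaction to give A6.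
- For it: it is at least as convergent as the chosen route, it keeps the gallate and the finished upper unit intact, and A6 is two deprotections from the target.
- Against it: C2' and C3' are created in the cycloaddition with relative control only. Their absolute sense would have to be induced by the remote upper-unit stereocentres, so a mixture of lower-unit diastereomers is expected.
- Against it: the cycloaddition needs heat on a gallate-bearing 4-arylflavan, and A7 itself already requires a C4 coupling.
- The chosen route takes C2' and C3' from 1 with certainty and creates only one stereocentre in its key step, under thermodynamic control.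

Key step: step 13

## Route

Remark on the chemistry: compounds 1, 5, 11, 17 and 19 are taken as purchasable. C1 of 16 and 18 is left configurationally undefined because it is ionised in step 11.

Step 1
Reactants: 1 (+)-catechin
Product: 2 5,7,3',4'-tetra-O-benzyl-(+)-catechin
Conditions: BnBr (4.4 equiv), K2CO3, DMF, 0 °C to rt
Reagents that add atoms: benzyl bromide, BrCc1ccccc1
Why: Williamson etherification; carbonate deprotonates only the four phenols, so the secondary hydroxyl stays free and C2 is not exposed to strong base.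

Step 2
Reactants: 2 5,7,3',4'-tetra-O-benzyl-(+)-catechin
Product: 3 penta-O-benzyl-(+)-catechin
Conditions: NaH, BnBr, DMF, 0 °C to rt
Reagents that add atoms: benzyl bromide, BrCc1ccccc1
Why: Williamson etherification of the remaining secondary alkoxide; with no free phenol left, the ring cannot open and the two stereocentres are safe.

Step 3
Reactants: 3 penta-O-benzyl-(+)-catechin
Product: 4 8-bromo-penta-O-benzyl-(+)-catechin
Conditions: NBS (1.05 equiv), CH2Cl2, −20 °C to rt
Reagents that add atoms: N-bromosuccinimide, O=C1CCC(=O)N1Br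
Why: Electrophilic aromatic bromination; the phloroglucinol-type ring is far more reactive than the catechol ring, and in 5,7-di-O-benzyl flavans C8 is the preferred position over C6.

Step 4
Reactants: 5 1,3-bis(benzyloxy)benzene
Product: 8 2,6-bis(benzyloxy)phenol, via 2,6-bis(benzyloxy)phenyllithium 6 (not isolated), via dimethyl 2,6-bis(benzyloxy)phenylboronate 7 (not isolated)
Conditions: n-BuLi, THF, 0 °C; B(OMe)3, −78 °C to rt; H2O2, aq NaOH, 0 °C
Reagents that add atoms: hydrogen peroxide, OO
Why: Directed ortho-metalation at the carbon flanked by both ether oxygens, borylation, and oxidative 1,2-aryl shift of the boronate to the phenol; the low lithiation temperature keeps benzylic deprotonation in check.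

Step 5
Reactants: 8 2,6-bis(benzyloxy)phenol
Product: 9 4-bromo-2,6-bis(benzyloxy)phenol
Conditions: NBS (1.0 equiv), CH2Cl2, −20 to 0 °C
Reagents that add atoms: N-bromosuccinimide, O=C1CCC(=O)N1Br
Why: Electrophilic aromatic bromination para to the hydroxyl; both ortho positions are occupied, so only the para carbon is activated by the strongest donor.

Step 6
Reactants: 9 4-bromo-2,6-bis(benzyloxy)phenol
Product: 10 [4-bromo-2,6-bis(benzyloxy)phenoxy]triisopropylsilane
Conditions: TIPSOTf, 2,6-lutidine, CH2Cl2, 0 °C to rt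
Reagents that add atoms: triisopropylsilyl trifluoromethanesulfonate, CC(C)[Si](C(C)C)(C(C)C)OS(=O)(=O)C(F)(F)F
Why: Silylation of a hindered phenol with a silyl triflate; the bulky silyl ether survives the Grignard, aryllithium and Lewis acid steps and is later removed by fluoride.

Step 7
Reactants: 10 [4-bromo-2,6-bis(benzyloxy)phenoxy]triisopropylsilane; 11 methyl (S)-glycidate
Product: 13 methyl (2S)-3-[3,5-bis(benzyloxy)-4-(triisopropylsilyloxy)phenyl]-2-hydroxypropanoate, via [3,5-bis(benzyloxy)-4-(triisopropylsilyloxy)phenyl]magnesium bromide 12 (not isolated)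
Conditions: Mg, THF, 45 °C; then CuI (10 mol %), 11, THF, −40 to −20 °C
Reagents that add atoms: none
Why: Grignard formation followed by copper-catalysed SN2 opening of the epoxide at its terminal carbon, which is faster than attack on the ester at low temperature; the stereocentre of 11 is not involved, so 13 is S, the configuration that becomes C3 of the target.

Step 8
Reactants: 4 8-bromo-penta-O-benzyl-(+)-catechin; 13 methyl (2S)-3-[3,5-bis(benzyloxy)-4-(triisopropylsilyloxy)phenyl]-2-hydroxypropanoate
Product: 15 (2S)-3-[3,5-bis(benzyloxy)-4-(triisopropylsilyloxy)phenyl]-2-hydroxy-1-(penta-O-benzylcatechin-8-yl)propan-1-one, via 8-lithio-penta-O-benzylcatechin 14 (not isolated)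
Conditions: 4, n-BuLi, THF, −78 °C; 13 pretreated with i-PrMgCl (1.0 equiv), THF, −78 °C; combine, −78 to −30 °C; aq NH4Cl
Reagents that add atoms: none
Why: Bromine–lithium exchange and nucleophilic acyl substitution on the ester; the magnesium-chelated tetrahedral intermediate lasts until work-up, the aryl ketone with two ortho substituents is too hindered for a second addition, and the neighbouring alkoxide suppresses enolisation so C2 stays S.

Step 9
Reactants: 15 (2S)-3-[3,5-bis(benzyloxy)-4-(triisopropylsilyloxy)phenyl]-2-hydroxy-1-(penta-O-benzylcatechin-8-yl)propan-1-one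
Product: 16 (1RS,2S)-3-[3,5-bis(benzyloxy)-4-(triisopropylsilyloxy)phenyl]-1-(penta-O-benzylcatechin-8-yl)propane-1,2-diol
Conditions: NaBH4, THF/MeOH, 0 °C
Reagents that add atoms: none
Why: Borohydride reduction of the ketone directly after isolation; the facial outcome at C1 does not matter because this carbon is ionised in step 11.

Step 10
Reactants: 16 (1RS,2S)-3-[3,5-bis(benzyloxy)-4-(triisopropylsilyloxy)phenyl]-1-(penta-O-benzylcatechin-8-yl)propane-1,2-diol; 17 3,4,5-tris(benzyloxy)benzoic acid
Product: 18 (1RS,2S)-3-[3,5-bis(benzyloxy)-4-(triisopropylsilyloxy)phenyl]-1-(penta-O-benzylcatechin-8-yl)propane-1,2-diyl bis[3,4,5-tris(benzyloxy)benzoate]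
Conditions: 17 (3 equiv), EDC·HCl, DMAP, CH2Cl2, rt
Reagents that add atoms: none
Why: Steglich esterification of both hydroxyls, which avoids any need to tell them apart; the C2 ester is the gallate of the target and the benzylic C1 ester is the leaving group for the next step.

Step 11
Reactants: 18 (1RS,2S)-3-[3,5-bis(benzyloxy)-4-(triisopropylsilyloxy)phenyl]-1-(penta-O-benzylcatechin-8-yl)propane-1,2-diyl bis[3,4,5-tris(benzyloxy)benzoate]; 19 3,5-bis(benzyloxy)phenol
Product: 21 (1R,2S)-1-[2,4-bis(benzyloxy)-6-hydroxyphenyl]-3-[3,5-bis(benzyloxy)-4-(triisopropylsilyloxy)phenyl]-1-(penta-O-benzylcatechin-8-yl)propan-2-yl 3,4,5-tris(benzyloxy)benzoate, via 4,5-trans-dioxolan-2-ylium ion 20 (not isolated)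
Conditions: 19 (4 equiv), TMSOTf (0.2 equiv), 4 Å MS, CH2Cl2, −78 to −30 °C; Et3N quench
Reagents that add atoms: none
Why: Friedel–Crafts alkylation through a benzylic cation (SN1): the Lewis acid ionises the C1 ester, the cation is stabilised by the three ring D oxygens ortho and para to C8', and the C2 gallate carbonyl caps it as the 4,5-trans dioxolan-2-ylium ion 20, so both C1 epimers of 18 converge. Phenol 19 opens 20 at C1 anti to the bridging oxygen and reacts through the carbon ortho to its hydroxyl, which is less hindered than the carbon between the two benzyloxy groups; this gives 1R, the 3,4-trans relationship of the target.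

Step 12
Reactants: 21 (1R,2S)-1-[2,4-bis(benzyloxy)-6-hydroxyphenyl]-3-[3,5-bis(benzyloxy)-4-(triisopropylsilyloxy)phenyl]-1-(penta-O-benzylcatechin-8-yl)propan-2-yl 3,4,5-tris(benzyloxy)benzoate
Product: 22 (1R,2S)-1-[2,4-bis(benzyloxy)-6-hydroxyphenyl]-3-[3,5-bis(benzyloxy)-4-hydroxyphenyl]-1-(penta-O-benzylcatechin-8-yl)propan-2-yl 3,4,5-tris(benzyloxy)benzoate
Conditions: TBAF, AcOH, THF, 0 °C
Reagents that add atoms: none
Why: Fluoride cleavage of the aryl silyl ether; the acetic acid buffer keeps the phenols protonated so that neither attacks the neighbouring ester.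

Step 13
Reactants: 22 (1R,2S)-1-[2,4-bis(benzyloxy)-6-hydroxyphenyl]-3-[3,5-bis(benzyloxy)-4-hydroxyphenyl]-1-(penta-O-benzylcatechin-8-yl)propan-2-yl 3,4,5-tris(benzyloxy)benzoate
Product: 24 dodeca-O-benzyl epigallocatechin-3-O-gallate-(4β→8)-catechin having the ring B 4-hydroxyl free, via ring B para-quinone methide 23 (not isolated)
Conditions: Ag2O (3 equiv), 4 Å MS, CH2Cl2, rt, dark; then Et3N (0.2 equiv), rt
Reagents that add atoms: none
Why: Ag2O removes two electrons and two protons from the syringol-type ring B phenol and its para benzylic CH2, giving para-quinone methide 23 whose exocyclic carbon is the future C2. The ring A hydroxyl then adds to that carbon in a 6-exo-trig 1,6-oxa-conjugate addition that rearomatises ring B, forms O1–C2 and closes pyran ring C. The closest known reaction type is the oxidative cyclisation of 1-(2-hydroxyaryl)-3-(4-hydroxy-3,5-dialkoxyphenyl)propanes to flavans through para-quinone methides, together with the base-induced C2 epimerisation of flavan-3-ols, which runs through the same ring-opened species. C2 is the only new stereocentre and is set by the substrate: the C4 aryl group escapes the peri benzyloxy group on C5 by standing pseudoaxial, the C3 gallate trans to it is then axial too, and ring B takes the equatorial place, which is the 2,3-cis (2R) isomer. Because the ring B hydroxyl is free in 24, the addition can revert to 23, so the product ratio can drift towards this most stable chair, and the small amount of Et3N is added for that purpose. The step needs chemoselective oxidation of one of two free phenols: ring B has two ortho alkoxy donors and a para alkyl group and can become a quinone methide, whereas the ring A phenol has its benzyloxy groups meta to the hydroxyl and no comparable outlet. Every other oxygen is a benzyl ether or part of the ester, so no second nucleophile competes for 23.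

Step 14
Reactants: 24 dodeca-O-benzyl epigallocatechin-3-O-gallate-(4β→8)-catechin having the ring B 4-hydroxyl free
Product: 25 epigallocatechin-3-O-gallate-(4β→8)-catechin
Conditions: H2 (1 atm), Pd(OH)2/C, THF/MeOH/H2O, rt
Reagents that add atoms: none
Why: Hydrogenolysis of all twelve benzyl ethers under neutral conditions, which leaves the ester, the flavan C–O bonds and the C4–C8' bond alone; no stereocentre is touched.

## Compound list

1 | (+)-catechin, (2R,3S)-2-(3,4-dihydroxyphenyl)chromane-3,5,7-triol | O[C@H]1Cc2c(O)cc(O)cc2O[C@@H]1c1ccc(O)c(O)c1 | starting material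

2 | 5,7,3',4'-tetra-O-benzyl-(+)-catechin, (2R,3S)-5,7-bis(benzyloxy)-2-[3,4-bis(benzyloxy)phenyl]chroman-3-ol | O[C@H]1Cc2c(OCc9ccccc9)cc(OCc9ccccc9)cc2O[C@@H]1c1ccc(OCc9ccccc9)c(OCc9ccccc9)c1 | intermediate

3 | penta-O-benzyl-(+)-catechin, (2R,3S)-3,5,7-tris(benzyloxy)-2-[3,4-bis(benzyloxy)phenyl]chromane | O(Cc9ccccc9)[C@H]1Cc2c(OCc9ccccc9)cc(OCc9ccccc9)cc2O[C@@H]1c1ccc(OCc9ccccc9)c(OCc9ccccc9)c1 | intermediate

4 | 8-bromo-penta-O-benzyl-(+)-catechin | O(Cc9ccccc9)[C@H]1Cc2c(OCc9ccccc9)cc(OCc9ccccc9)c(Br)c2O[C@@H]1c1ccc(OCc9ccccc9)c(OCc9ccccc9)c1 | intermediate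

5 | 1,3-bis(benzyloxy)benzene | c1cc(OCc9ccccc9)cc(OCc9ccccc9)c1 | starting material

6 | 2,6-bis(benzyloxy)phenyllithium | [Li]c1c(OCc9ccccc9)cccc1OCc9ccccc9 | intermediate (not isolated)

7 | dimethyl 2,6-bis(benzyloxy)phenylboronate | COB(OC)c1c(OCc9ccccc9)cccc1OCc9ccccc9 | intermediate (not isolated)

8 | 2,6-bis(benzyloxy)phenol | Oc1c(OCc9ccccc9)cccc1OCc9ccccc9 | intermediate

9 | 4-bromo-2,6-bis(benzyloxy)phenol | Oc1c(OCc9ccccc9)cc(Br)cc1OCc9ccccc9 | intermediate

10 | [4-bromo-2,6-bis(benzyloxy)phenoxy]triisopropylsilane | CC(C)[Si](C(C)C)(C(C)C)Oc1c(OCc9ccccc9)cc(Br)cc1OCc9ccccc9 | intermediate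

11 | methyl (S)-glycidate, methyl (2S)-oxirane-2-carboxylate | COC(=O)[C@@H]1CO1 | starting material

12 | [3,5-bis(benzyloxy)-4-(triisopropylsilyloxy)phenyl]magnesium bromide | Br[Mg]c1cc(OCc9ccccc9)c(O[Si](C(C)C)(C(C)C)C(C)C)c(OCc9ccccc9)c1 | intermediate (not isolated)

13 | methyl (2S)-3-[3,5-bis(benzyloxy)-4-(triisopropylsilyloxy)phenyl]-2-hydroxypropanoate | COC(=O)[C@@H](O)Cc1cc(OCc9ccccc9)c(O[Si](C(C)C)(C(C)C)C(C)C)c(OCc9ccccc9)c1 | intermediate

14 | 8-lithio-penta-O-benzylcatechin | [Li]c2c(OCc9ccccc9)cc(OCc9ccccc9)c3c2O[C@H](c2ccc(OCc9ccccc9)c(OCc9ccccc9)c2)[C@@H](OCc9ccccc9)C3 | intermediate (not isolated)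

15 | (2S)-3-[3,5-bis(benzyloxy)-4-(triisopropylsilyloxy)phenyl]-2-hydroxy-1-(penta-O-benzylcatechin-8-yl)propan-1-one | O=C([C@@H](O)Cc1cc(OCc9ccccc9)c(O[Si](C(C)C)(C(C)C)C(C)C)c(OCc9ccccc9)c1)c2c(OCc9ccccc9)cc(OCc9ccccc9)c3c2O[C@H](c2ccc(OCc9ccccc9)c(OCc9ccccc9)c2)[C@@H](OCc9ccccc9)C3 | intermediate

16 | (1RS,2S)-3-[3,5-bis(benzyloxy)-4-(triisopropylsilyloxy)phenyl]-1-(penta-O-benzylcatechin-8-yl)propane-1,2-diol (both C1 epimers) | OC([C@@H](O)Cc1cc(OCc9ccccc9)c(O[Si](C(C)C)(C(C)C)C(C)C)c(OCc9ccccc9)c1)c2c(OCc9ccccc9)cc(OCc9ccccc9)c3c2O[C@H](c2ccc(OCc9ccccc9)c(OCc9ccccc9)c2)[C@@H](OCc9ccccc9)C3 | intermediate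

17 | 3,4,5-tris(benzyloxy)benzoic acid | OC(=O)c1cc(OCc9ccccc9)c(OCc9ccccc9)c(OCc9ccccc9)c1 | starting material

18 | (1RS,2S)-3-[3,5-bis(benzyloxy)-4-(triisopropylsilyloxy)phenyl]-1-(penta-O-benzylcatechin-8-yl)propane-1,2-diyl bis[3,4,5-tris(benzyloxy)benzoate] (both C1 epimers) | O=C(OC([C@@H](OC(=O)c1cc(OCc9ccccc9)c(OCc9ccccc9)c(OCc9ccccc9)c1)Cc1cc(OCc9ccccc9)c(O[Si](C(C)C)(C(C)C)C(C)C)c(OCc9ccccc9)c1)c2c(OCc9ccccc9)cc(OCc9ccccc9)c3c2O[C@H](c2ccc(OCc9ccccc9)c(OCc9ccccc9)c2)[C@@H](OCc9ccccc9)C3)c1cc(OCc9ccccc9)c(OCc9ccccc9)c(OCc9ccccc9)c1 | intermediate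

19 | 3,5-bis(benzyloxy)phenol | Oc1cc(OCc9ccccc9)cc(OCc9ccccc9)c1 | starting material

20 | 4,5-trans-4-[3,5-bis(benzyloxy)-4-(triisopropylsilyloxy)benzyl]-5-(penta-O-benzylcatechin-8-yl)-2-[3,4,5-tris(benzyloxy)phenyl]-1,3-dioxolan-2-ylium cation | [O+]5=C(c4cc(OCc9ccccc9)c(OCc9ccccc9)c(OCc9ccccc9)c4)O[C@@H](Cc1cc(OCc9ccccc9)c(O[Si](C(C)C)(C(C)C)C(C)C)c(OCc9ccccc9)c1)[C@@H]5c2c(OCc9ccccc9)cc(OCc9ccccc9)c3c2O[C@H](c2ccc(OCc9ccccc9)c(OCc9ccccc9)c2)[C@@H](OCc9ccccc9)C3 | intermediate (not isolated)

21 | (1R,2S)-1-[2,4-bis(benzyloxy)-6-hydroxyphenyl]-3-[3,5-bis(benzyloxy)-4-(triisopropylsilyloxy)phenyl]-1-(penta-O-benzylcatechin-8-yl)propan-2-yl 3,4,5-tris(benzyloxy)benzoate | O=C(O[C@@H](Cc1cc(OCc9ccccc9)c(O[Si](C(C)C)(C(C)C)C(C)C)c(OCc9ccccc9)c1)[C@@H](c2c(OCc9ccccc9)cc(OCc9ccccc9)c3c2O[C@H](c2ccc(OCc9ccccc9)c(OCc9ccccc9)c2)[C@@H](OCc9ccccc9)C3)c2c(OCc9ccccc9)cc(OCc9ccccc9)cc2O)c1cc(OCc9ccccc9)c(OCc9ccccc9)c(OCc9ccccc9)c1 | intermediate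

22 | (1R,2S)-1-[2,4-bis(benzyloxy)-6-hydroxyphenyl]-3-[3,5-bis(benzyloxy)-4-hydroxyphenyl]-1-(penta-O-benzylcatechin-8-yl)propan-2-yl 3,4,5-tris(benzyloxy)benzoate | O=C(O[C@@H](Cc1cc(OCc9ccccc9)c(O)c(OCc9ccccc9)c1)[C@@H](c2c(OCc9ccccc9)cc(OCc9ccccc9)c3c2O[C@H](c2ccc(OCc9ccccc9)c(OCc9ccccc9)c2)[C@@H](OCc9ccccc9)C3)c2c(OCc9ccccc9)cc(OCc9ccccc9)cc2O)c1cc(OCc9ccccc9)c(OCc9ccccc9)c(OCc9ccccc9)c1 | intermediate (precursor of the key step)

23 | para-quinone methide of 22, 4-alkylidene-2,6-bis(benzyloxy)cyclohexa-2,5-dien-1-one whose exocyclic carbon is the future C2 | O=C(O[C@@H](C=C1C=C(OCc9ccccc9)C(=O)C(OCc9ccccc9)=C1)[C@@H](c2c(OCc9ccccc9)cc(OCc9ccccc9)c3c2O[C@H](c2ccc(OCc9ccccc9)c(OCc9ccccc9)c2)[C@@H](OCc9ccccc9)C3)c2c(OCc9ccccc9)cc(OCc9ccccc9)cc2O)c1cc(OCc9ccccc9)c(OCc9ccccc9)c(OCc9ccccc9)c1 | intermediate (not isolated)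

24 | dodeca-O-benzyl epigallocatechin-3-O-gallate-(4β→8)-catechin having the ring B 4-hydroxyl free, (2R,3R,4R) in the upper unit | O=C(O[C@@H]1[C@@H](c2c(OCc9ccccc9)cc(OCc9ccccc9)c3c2O[C@H](c2ccc(OCc9ccccc9)c(OCc9ccccc9)c2)[C@@H](OCc9ccccc9)C3)c2c(OCc9ccccc9)cc(OCc9ccccc9)cc2O[C@@H]1c1cc(OCc9ccccc9)c(O)c(OCc9ccccc9)c1)c1cc(OCc9ccccc9)c(OCc9ccccc9)c(OCc9ccccc9)c1 | intermediate (product of the key step)

25 | epigallocatechin-3-O-gallate-(4β→8)-catechin, CNP0129434.1 | O=C(O[C@@H]1[C@@H](c2c(O)cc(O)c3c2O[C@H](c2ccc(O)c(O)c2)[C@@H](O)C3)c2c(O)cc(O)cc2O[C@@H]1c1cc(O)c(O)c(O)c1)c1cc(O)c(O)c(O)c1 | target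

## Step count and least certain steps

Total: 14 steps. Longest linear sequence: 11 steps (5 to 25 through steps 4 to 14).

**Step 13 (key step).** The most likely failure is incomplete stereocontrol at C2. Closure through the all-equatorial chair, or delivery of O1 anti to a gallate carbonyl that has bridged onto the quinone methide, leads to the 2,3-trans epimer. The energy gap that favours the cis chair may be too small for clean equilibration, and tautomerisation of the quinone methide to a styrene would drain material at the same time.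

Fallback: the upper unit is taken with ring C already closed. The sequence sets out from 3 and 17 and returns at 25. Purchased (−)-epigallocatechin F1 is benzylated on its five phenols (BnBr, K2CO3) to penta-O-benzylepigallocatechin F2. F2 is oxidised at C4 with DDQ in the presence of 2-ethoxyethanol to the 4β-(2-ethoxyethoxy) ether F3. F3 is condensed with an excess of 3 under TMSOTf at −78 °C, where the C3 oxygen sends the nucleophile to the β face, to give the 4β→8 dimer with a free 3-hydroxyl F4. Esterification with 17 (EDC·HCl, DMAP) gives the trideca-O-benzyl gallate F5, and hydrogenolysis over Pd(OH)2/C gives 25.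

**Step 11.** The most likely failure is erosion of facial selectivity at C1. This happens if the open benzylic cation reacts faster than its dioxolanylium form, so that the phenol enters on the face of the ester oxygen. Attack of the cation on ring B of the same molecule is a lesser competing path.

Fallback: the roles of the two arenes are exchanged, so that a preference for attack anti to the CH2 aryl group now leads to the wanted epimer. The sequence sets out from 19, 13 and 3 and returns at 22. Phenol 19 is converted to 1,3-bis(benzyloxy)-5-(methoxymethoxy)benzene F6 (MOMCl, i-Pr2NEt). F6 is lithiated between the acetal oxygen and a benzyloxy group (n-BuLi, THF, 0 °C) and added to the magnesium alkoxide of 13 to give the ring A aryl ketone F7. NaBH4 reduces F7 to the diol F8. TMSOTf ionises the benzylic hydroxyl of F8, now next to ring A, and 3 attacks through C8 without a participating ester to give the (1R,2S) triarylpropan-2-ol F9. Esterification with 17 (EDC·HCl, DMAP) gives the gallate F10. Removal of the acetal (dilute HCl, MeOH/THF) and of the silyl group (TBAF, AcOH) gives 22.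

**Step 8.** The most likely failure is stalling of the acyl substitution. The aryllithium, hindered by two ortho substituents, may act as a base towards the ester or be quenched by proton transfer before it adds. Any enolisation of the hydroxy ketone before reduction would also erode C2.

Fallback: the carbonyl partner is changed from ester to aldehyde. The sequence sets out from 13 and returns at 16. Ester 13 is silylated (TESCl, imidazole) to methyl (2S)-3-aryl-2-(triethylsilyloxy)propanoate F11, which DIBAL-H at −78 °C reduces to the (S)-α-silyloxy aldehyde F12. Aryllithium 14 adds to F12 to give the mono-silylated diol F13; silyl migration between the two oxygens is of no consequence. Pyridine-buffered HF·pyridine removes the triethylsilyl group to give 16.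

## Further compounds

F1 | step 13 | (−)-epigallocatechin | O[C@@H]1Cc2c(O)cc(O)cc2O[C@@H]1c1cc(O)c(O)c(O)c1

F2 | step 13 | 5,7,3',4',5'-penta-O-benzyl-(−)-epigallocatechin | O[C@@H]1Cc2c(OCc9ccccc9)cc(OCc9ccccc9)cc2O[C@@H]1c1cc(OCc9ccccc9)c(OCc9ccccc9)c(OCc9ccccc9)c1

F3 | step 13 | 4β-(2-ethoxyethoxy)-penta-O-benzyl-(−)-epigallocatechin | O[C@@H]1[C@@H](OCCOCC)c2c(OCc9ccccc9)cc(OCc9ccccc9)cc2O[C@@H]1c1cc(OCc9ccccc9)c(OCc9ccccc9)c(OCc9ccccc9)c1

F4 | step 13 | deca-O-benzyl epigallocatechin-(4β→8)-catechin with free 3-hydroxyl | O[C@@H]1[C@@H](c2c(OCc9ccccc9)cc(OCc9ccccc9)c3c2O[C@H](c2ccc(OCc9ccccc9)c(OCc9ccccc9)c2)[C@@H](OCc9ccccc9)C3)c2c(OCc9ccccc9)cc(OCc9ccccc9)cc2O[C@@H]1c1cc(OCc9ccccc9)c(OCc9ccccc9)c(OCc9ccccc9)c1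

F5 | step 13 | trideca-O-benzyl epigallocatechin-3-O-gallate-(4β→8)-catechin | O=C(O[C@@H]1[C@@H](c2c(OCc9ccccc9)cc(OCc9ccccc9)c3c2O[C@H](c2ccc(OCc9ccccc9)c(OCc9ccccc9)c2)[C@@H](OCc9ccccc9)C3)c2c(OCc9ccccc9)cc(OCc9ccccc9)cc2O[C@@H]1c1cc(OCc9ccccc9)c(OCc9ccccc9)c(OCc9ccccc9)c1)c1cc(OCc9ccccc9)c(OCc9ccccc9)c(OCc9ccccc9)c1

F6 | step 11 | 1,3-bis(benzyloxy)-5-(methoxymethoxy)benzene | COCOc1cc(OCc9ccccc9)cc(OCc9ccccc9)c1

F7 | step 11 | (2S)-1-[2,4-bis(benzyloxy)-6-(methoxymethoxy)phenyl]-3-[3,5-bis(benzyloxy)-4-(triisopropylsilyloxy)phenyl]-2-hydroxypropan-1-one | O=C([C@@H](O)Cc1cc(OCc9ccccc9)c(O[Si](C(C)C)(C(C)C)C(C)C)c(OCc9ccccc9)c1)c2c(OCOC)cc(OCc9ccccc9)cc2OCc9ccccc9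

F8 | step 11 | (1RS,2S)-1-[2,4-bis(benzyloxy)-6-(methoxymethoxy)phenyl]-3-[3,5-bis(benzyloxy)-4-(triisopropylsilyloxy)phenyl]propane-1,2-diol | OC([C@@H](O)Cc1cc(OCc9ccccc9)c(O[Si](C(C)C)(C(C)C)C(C)C)c(OCc9ccccc9)c1)c2c(OCOC)cc(OCc9ccccc9)cc2OCc9ccccc9

F9 | step 11 | (1R,2S)-1-[2,4-bis(benzyloxy)-6-(methoxymethoxy)phenyl]-3-[3,5-bis(benzyloxy)-4-(triisopropylsilyloxy)phenyl]-1-(penta-O-benzylcatechin-8-yl)propan-2-ol | O[C@@H](Cc1cc(OCc9ccccc9)c(O[Si](C(C)C)(C(C)C)C(C)C)c(OCc9ccccc9)c1)[C@@H](c2c(OCc9ccccc9)cc(OCc9ccccc9)c3c2O[C@H](c2ccc(OCc9ccccc9)c(OCc9ccccc9)c2)[C@@H](OCc9ccccc9)C3)c2c(OCc9ccccc9)cc(OCc9ccccc9)cc2OCOC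

F10 | step 11 | (1R,2S)-1-[2,4-bis(benzyloxy)-6-(methoxymethoxy)phenyl]-3-[3,5-bis(benzyloxy)-4-(triisopropylsilyloxy)phenyl]-1-(penta-O-benzylcatechin-8-yl)propan-2-yl 3,4,5-tris(benzyloxy)benzoate | O=C(O[C@@H](Cc1cc(OCc9ccccc9)c(O[Si](C(C)C)(C(C)C)C(C)C)c(OCc9ccccc9)c1)[C@@H](c2c(OCc9ccccc9)cc(OCc9ccccc9)c3c2O[C@H](c2ccc(OCc9ccccc9)c(OCc9ccccc9)c2)[C@@H](OCc9ccccc9)C3)c2c(OCc9ccccc9)cc(OCc9ccccc9)cc2OCOC)c1cc(OCc9ccccc9)c(OCc9ccccc9)c(OCc9ccccc9)c1

F11 | step 8 | methyl (2S)-3-[3,5-bis(benzyloxy)-4-(triisopropylsilyloxy)phenyl]-2-(triethylsilyloxy)propanoate | COC(=O)[C@@H](O[Si](CC)(CC)CC)Cc1cc(OCc9ccccc9)c(O[Si](C(C)C)(C(C)C)C(C)C)c(OCc9ccccc9)c1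

F12 | step 8 | (2S)-3-[3,5-bis(benzyloxy)-4-(triisopropylsilyloxy)phenyl]-2-(triethylsilyloxy)propanal | O=C[C@@H](O[Si](CC)(CC)CC)Cc1cc(OCc9ccccc9)c(O[Si](C(C)C)(C(C)C)C(C)C)c(OCc9ccccc9)c1

F13 | step 8 | (1RS,2S)-3-[3,5-bis(benzyloxy)-4-(triisopropylsilyloxy)phenyl]-1-(penta-O-benzylcatechin-8-yl)-2-(triethylsilyloxy)propan-1-ol | OC([C@@H](O[Si](CC)(CC)CC)Cc1cc(OCc9ccccc9)c(O[Si](C(C)C)(C(C)C)C(C)C)c(OCc9ccccc9)c1)c2c(OCc9ccccc9)cc(OCc9ccccc9)c3c2O[C@H](c2ccc(OCc9ccccc9)c(OCc9ccccc9)c2)[C@@H](OCc9ccccc9)C3

A1 | alternative 1 | 3-O-methoxymethyl deca-O-benzyl epigallocatechin-(4β→8)-catechin | COCO[C@@H]1[C@@H](c2c(OCc9ccccc9)cc(OCc9ccccc9)c3c2O[C@H](c2ccc(OCc9ccccc9)c(OCc9ccccc9)c2)[C@@H](OCc9ccccc9)C3)c2c(OCc9ccccc9)cc(OCc9ccccc9)cc2O[C@@H]1c1cc(OCc9ccccc9)c(OCc9ccccc9)c(OCc9ccccc9)c1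

A2 | alternative 1 | open-chain diol precursor of A1 with free C2 and C2' hydroxyls, an iodide on C8a of ring A and a bromide on C8a' of ring D | COCO[C@@H]([C@H](O)c1cc(OCc9ccccc9)c(OCc9ccccc9)c(OCc9ccccc9)c1)[C@@H](c2c(OCc9ccccc9)cc(OCc9ccccc9)c(C[C@H](OCc9ccccc9)[C@H](O)c3ccc(OCc9ccccc9)c(OCc9ccccc9)c3)c2Br)c2c(OCc9ccccc9)cc(OCc9ccccc9)cc2I

A3 | alternative 2 | upper unit bearing at C4 the ring D phenol (7'-triisopropylsilyloxy, 5'-benzyloxy, acetonide side chain on C4a', 3-O-tert-butyldimethylsilyl) | CC(C)(C)[Si](C)(C)O[C@@H]1[C@@H](c2c(O[Si](C(C)C)(C(C)C)C(C)C)cc(OCc9ccccc9)c(C[C@@H]3OC(C)(C)O[C@H]3c4ccc(OCc9ccccc9)c(OCc9ccccc9)c4)c2O)c2c(OCc9ccccc9)cc(OCc9ccccc9)cc2O[C@@H]1c1cc(OCc9ccccc9)c(OCc9ccccc9)c(OCc9ccccc9)c1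

A4 | alternative 2 | 3-benzyloxy-4-{[(4S,5S)-configured 5-(3,4-dibenzyloxyphenyl)-2,2-dimethyl-1,3-dioxolan-4-yl]methyl}cyclobut-2-en-1-one (acetonide stereocentres as in A3) | O=C1C=C(OCc9ccccc9)C1C[C@@H]3OC(C)(C)O[C@H]3c4ccc(OCc9ccccc9)c(OCc9ccccc9)c4

A5 | alternative 2 | penta-O-benzyl 3-O-tert-butyldimethylsilyl epigallocatechin carrying a (triisopropylsilyloxy)ethynyl group at C4β | CC(C)(C)[Si](C)(C)O[C@@H]1[C@@H](C#CO[Si](C(C)C)(C(C)C)C(C)C)c2c(OCc9ccccc9)cc(OCc9ccccc9)cc2O[C@@H]1c1cc(OCc9ccccc9)c(OCc9ccccc9)c(OCc9ccccc9)c1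

A6 | alternative 3 | dodeca-O-benzyl derivative of the target with a 3'-O-allyloxycarbonyl group | O=C(O[C@@H]1[C@@H](c2c(OCc9ccccc9)cc(OCc9ccccc9)c3c2O[C@H](c2ccc(OCc9ccccc9)c(OCc9ccccc9)c2)[C@@H](OC(=O)OCC=C)C3)c2c(OCc9ccccc9)cc(OCc9ccccc9)cc2O[C@@H]1c1cc(OCc9ccccc9)c(OCc9ccccc9)c(OCc9ccccc9)c1)c1cc(OCc9ccccc9)c(OCc9ccccc9)c(OCc9ccccc9)c1

A7 | alternative 3 | octa-O-benzyl epigallocatechin gallate carrying a 2-hydroxy-4,6-bis(benzyloxy)phenyl group at C4β | O=C(O[C@@H]1[C@@H](c2c(OCc9ccccc9)cc(OCc9ccccc9)cc2O)c2c(OCc9ccccc9)cc(OCc9ccccc9)cc2O[C@@H]1c1cc(OCc9ccccc9)c(OCc9ccccc9)c(OCc9ccccc9)c1)c1cc(OCc9ccccc9)c(OCc9ccccc9)c(OCc9ccccc9)c1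

A8 | alternative 3 | allyl (E)-2-[3,4-bis(benzyloxy)phenyl]ethenyl carbonate | C=CCOC(=O)O/C=C/c1ccc(OCc2ccccc2)c(OCc2ccccc2)c1

A9 | alternative 3 | formaldehyde | C=O
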